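**Plan**

- Ring B (the quinone) is numbered C1'(=O), C2'(OMe), C3'(OMe), C4'(=O), C5' (bonded to chroman C3), C6'(H). The retrosynthesis cuts it at C1'–C2' and C5'–C6', a [4+2] between a C2'–C5' diene and a C6'–C1' alkyne.
- The feature that allows this: ring B carries oxygen on four neighbouring carbons and has one free CH. C2', C3' and C4' are the ester, α-methoxy and ketone carbons of an α-methoxy-β-keto ester, and C5' is its γ-carbon. C6'–C1' is but-3-yn-2-one, whose activating acetyl group is later exchanged for oxygen.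
- Further cuts: C4'–C3' (Claisen) back to a chroman-3-ylacetic Weinreb amide, O1–C8a of ring C (Pd C–O coupling), and the C3–C4 Stobbe alkene, back to a bromo-syringaldehyde benzyl ether and dimethyl succinate.
- Forward order: ring A is bought, ring C is closed second, and ring B is built last from the open chain. Methylation, Baeyer–Villiger oxidation, oxidative demethylation and debenzylation then give the hydroxy quinone.
- Stereochemistry: the single stereocenter C3 (S) is set by Rh/DuPhos hydrogenation of the Stobbe half-ester (step 3) and is never α to a carbonyl after step 4.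

Key step: step 9

Assumption: (R,R)-Et-DuPhos is taken as the ligand antipode that gives (S)-5; if the sense proves opposite, the (S,S) ligand is used and nothing else changes.

**Route**

Step 1
Reactants: 1 4-(benzyloxy)-3,5-dimethoxybenzaldehyde
Product: 2 4-(benzyloxy)-2-bromo-3,5-dimethoxybenzaldehyde
Conditions: NBS, MeCN, rt to 40 °C, dark
Reagents that add atoms: N-bromosuccinimide, O=C1CCC(=O)N1Br
Why: Electrophilic aromatic bromination; the two free ring positions are equivalent by symmetry and each is activated by an ortho and a para methoxy group, so a single monobromide should form, and the bromine marks the carbon that later becomes C8a.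

Step 2
Reactants: 2 4-(benzyloxy)-2-bromo-3,5-dimethoxybenzaldehyde; 3 dimethyl succinate
Product: 4 (E)-4-[4-(benzyloxy)-2-bromo-3,5-dimethoxyphenyl]-3-(methoxycarbonyl)but-3-enoic acid
Conditions: NaOMe, MeOH, reflux; then 2 M HCl
Reagents that add atoms: none
Why: Stobbe condensation (aldol addition, lactonization to the paraconic ester, E1cB ring opening) should give the (E)-alkylidene half-ester, which differentiates the two carboxyl carbons: the conjugated ester is the future C2 and the free acid the future C4'.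

Step 3
Reactants: 4 (E)-4-[4-(benzyloxy)-2-bromo-3,5-dimethoxyphenyl]-3-(methoxycarbonyl)but-3-enoic acid
Product: 5 (3S)-4-[4-(benzyloxy)-2-bromo-3,5-dimethoxyphenyl]-3-(methoxycarbonyl)butanoic acid
Conditions: H2 (5 bar), [Rh(cod)((R,R)-Et-DuPhos)]BF4 (1 mol%), NaOMe (0.1 equiv), MeOH, rt
Reagents that add atoms: none
Why: Rhodium-catalyzed asymmetric hydrogenation of an itaconate-type half-ester, in which carboxylate and alkene chelate the metal; the chiral bisphosphine sets C3 as S, and the homogeneous catalyst should leave the aryl bromide and the benzyl ether alone.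

Step 4
Reactants: 5 (3S)-4-[4-(benzyloxy)-2-bromo-3,5-dimethoxyphenyl]-3-(methoxycarbonyl)butanoic acid
Product: 7 (4S)-4-{[4-(benzyloxy)-2-bromo-3,5-dimethoxyphenyl]methyl}oxolan-2-one, via hydroxy acid 6 (not isolated)
Conditions: KOH (1 equiv), EtOH; CaCl2, NaBH4, −10 °C to rt; then 2 M HCl
Reagents that add atoms: none
Why: Calcium borohydride reduces the methyl ester but not the carboxylate, and acidification closes the γ-lactone; after reduction the stereocenter is no longer α to a carbonyl and should keep its configuration.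

Step 5
Reactants: 7 (4S)-4-{[4-(benzyloxy)-2-bromo-3,5-dimethoxyphenyl]methyl}oxolan-2-one
Product: 8 (3S)-4-[4-(benzyloxy)-2-bromo-3,5-dimethoxyphenyl]-3-(hydroxymethyl)-N-methoxy-N-methylbutanamide
Conditions: MeNH(OMe)·HCl, i-PrMgCl, THF, −20 °C (amide preformed); then 7, −20 to 0 °C; sat. NH4Cl; used at once
Reagents that add atoms: N,O-dimethylhydroxylamine hydrochloride, CNOC.Cl
Why: Aminolysis of a lactone by the magnesium amide of N,O-dimethylhydroxylamine (Weinreb amide formation) frees the primary alcohol for ring closure; the Grignard reagent is consumed before the lactone is added, so the aryl bromide is not exchanged.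

Step 6
Reactants: 8 (3S)-4-[4-(benzyloxy)-2-bromo-3,5-dimethoxyphenyl]-3-(hydroxymethyl)-N-methoxy-N-methylbutanamide
Product: 9 2-[(3S)-7-(benzyloxy)-6,8-dimethoxy-3,4-dihydro-2H-chromen-3-yl]-N-methoxy-N-methylacetamide
Conditions: Pd(OAc)2 (3 mol%), 2-(di-tert-butylphosphino)-1,1'-binaphthyl (4 mol%), Cs2CO3, toluene, 65 °C
Reagents that add atoms: none
Why: Palladium-catalyzed intramolecular C–O coupling (Buchwald–Hartwig etherification) of the primary alcohol with the ortho aryl bromide, a 6-exo closure of ring C that bulky electron-rich phosphines favour over β-hydride elimination; C3 is not involved.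

Step 7
Reactants: 9 2-[(3S)-7-(benzyloxy)-6,8-dimethoxy-3,4-dihydro-2H-chromen-3-yl]-N-methoxy-N-methylacetamide; 10 methyl methoxyacetate
Product: 11 methyl 4-[(3S)-7-(benzyloxy)-6,8-dimethoxy-3,4-dihydro-2H-chromen-3-yl]-2-methoxy-3-oxobutanoate (mixture of C2 epimers and enol)
Conditions: LiN(i-Pr)2 (2.5 equiv), 10 (2.5 equiv), THF, −78 °C; then 9, −78 to −30 °C; sat. NH4Cl
Reagents that add atoms: none
Why: Crossed Claisen acylation of the lithium enolate of methyl methoxyacetate by a Weinreb amide; the chelated tetrahedral intermediate prevents double addition, and the new α-carbon may stay a mixture because it becomes sp2 in the next step.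

Step 8
Reactants: 11 methyl 4-[(3S)-7-(benzyloxy)-6,8-dimethoxy-3,4-dihydro-2H-chromen-3-yl]-2-methoxy-3-oxobutanoate
Product: 12 (3S)-7-(benzyloxy)-3-[(1Z)-3,4-dimethoxy-2,4-bis(trimethylsilyloxy)buta-1,3-dien-1-yl]-6,8-dimethoxy-3,4-dihydro-2H-chromene (ketene acetal geometry not controlled)
Conditions: Me3SiOTf (2.3 equiv), Et3N (3 equiv), Et2O, 0 °C to rt; ammonium salt layer removed, concentrated, used crude
Reagents that add atoms: trimethylsilyl trifluoromethanesulfonate, C[Si](C)(C)OS(=O)(=O)C(F)(F)F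
Why: Double O-silylation of a β-keto ester with silyl triflate and amine gives the 1-alkoxy-1,3-bis(silyloxy)diene (bis-silyl dienol ether formation); after the first silylation only the chain CH2 can be enolized, and the chroman should sit cis to the silyloxy group (Z).

Step 9
Reactants: 12 (3S)-7-(benzyloxy)-3-[(1Z)-3,4-dimethoxy-2,4-bis(trimethylsilyloxy)buta-1,3-dien-1-yl]-6,8-dimethoxy-3,4-dihydro-2H-chromene; 13 but-3-yn-2-one
Product: 15 1-{5-[(3S)-7-(benzyloxy)-6,8-dimethoxy-3,4-dihydro-2H-chromen-3-yl]-2,4-dihydroxy-3-methoxyphenyl}ethan-1-one, via cycloadduct 14 (not isolated)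
Conditions: 13 (1.5 equiv), toluene, 0 to 50 °C; then 1 M HCl, THF, rt
Reagents that add atoms: none
Why: The bis(silyloxy)diene attacks the unsubstituted β-carbon of the ynone with its chroman-bearing terminus, the position of highest HOMO coefficient because the ketene-acetal oxygens and the 3-silyloxy group both push electron density there, and the ketene-acetal carbon closes onto the acetyl-bearing carbon in an asynchronous [4+2] cycloaddition to give cyclohexa-1,4-diene 14; aqueous acid then removes the silyl groups and expels methanol across C2'/C5', which aromatizes the ring. The closest known reaction type is the Diels–Alder reaction of 1-alkoxy-3-silyloxy- and 1,1-dialkoxy-3-silyloxybutadienes with acetylenic ketones, followed by eliminative aromatization to oxygenated aryl ketones. Ring B is the only ring closed, by intermolecular [4+2] union of a four-carbon and a two-carbon unit in which C5'–C6' and C1'–C2' form in the same cycloaddition. No stereocenter is created, since the two sp3 carbons of 14 are erased on aromatization, and C3 of the chroman is not deprotonated under the neutral thermal conditions. The selectivity that matters is regiochemical (acetyl next to C2', hydrogen on C6'), and it is secured by the matched polarization of the diene (nucleophilic at C5') and the ynone (electrophilic at its CH carbon); the (Z) enol ether keeps the chroman on the outside of the s-cis diene so that the hindered terminus can still be reached.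

Step 10
Reactants: 15 1-{5-[(3S)-7-(benzyloxy)-6,8-dimethoxy-3,4-dihydro-2H-chromen-3-yl]-2,4-dihydroxy-3-methoxyphenyl}ethan-1-one
Product: 16 1-{5-[(3S)-7-(benzyloxy)-6,8-dimethoxy-3,4-dihydro-2H-chromen-3-yl]-2,3,4-trimethoxyphenyl}ethan-1-one
Conditions: MeI (excess), K2CO3, DMF, 50 °C
Reagents that add atoms: iodomethane, CI
Why: Williamson O-methylation of both phenols (the chelated ortho hydroxyl needs warm DMF); K2CO3 is too weak to enolize the aryl ketone, and any 2'-O-methyl ether formed in step 9 by loss of silanol in place of methanol converges to the same product.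

Step 11
Reactants: 16 1-{5-[(3S)-7-(benzyloxy)-6,8-dimethoxy-3,4-dihydro-2H-chromen-3-yl]-2,3,4-trimethoxyphenyl}ethan-1-one
Product: 18 5-[(3S)-7-(benzyloxy)-6,8-dimethoxy-3,4-dihydro-2H-chromen-3-yl]-2,3,4-trimethoxyphenol, via aryl acetate 17 (not isolated)
Conditions: mCPBA, CH2Cl2, 0 °C to rt; then K2CO3 (cat.), MeOH, rt
Reagents that add atoms: 3-chloroperbenzoic acid, OOC(=O)c1cccc(Cl)c1
Why: Baeyer–Villiger oxidation in which the electron-rich aryl group migrates in preference to methyl, followed by methanolysis of the aryl acetate; this turns the acetyl-bearing C1' into the fourth oxygenated carbon of ring B.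

Step 12
Reactants: 18 5-[(3S)-7-(benzyloxy)-6,8-dimethoxy-3,4-dihydro-2H-chromen-3-yl]-2,3,4-trimethoxyphenol
Product: 19 5-[(3S)-7-(benzyloxy)-6,8-dimethoxy-3,4-dihydro-2H-chromen-3-yl]-2,3-dimethoxycyclohexa-2,5-diene-1,4-dione
Conditions: PhI(OAc)2 (1.1 equiv), MeCN/H2O, 0 °C
Reagents that add atoms: water, O
Why: Oxidative demethylation of a para-methoxyphenol by PhI(OAc)2 in aqueous acetonitrile: water adds at C4', para to the phenol oxygen, and methanol is lost to give the para-quinone; the fully etherified ring A has no free phenol and should not react.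

Step 13
Reactants: 19 5-[(3S)-7-(benzyloxy)-6,8-dimethoxy-3,4-dihydro-2H-chromen-3-yl]-2,3-dimethoxycyclohexa-2,5-diene-1,4-dione
Product: 21 5-[(3S)-7-hydroxy-6,8-dimethoxy-3,4-dihydro-2H-chromen-3-yl]-2,3-dimethoxycyclohexa-2,5-diene-1,4-dione, via hydroquinone 20 (not isolated)
Conditions: H2 (1 atm), 10% Pd/C, EtOAc, rt; filter; then air (O2), EtOAc, rt
Reagents that add atoms: none
Why: Hydrogenolysis of the benzyl ether, which also reduces the quinone to hydroquinone 20; the 2,3-dimethoxyhydroquinone is reoxidized by oxygen far more readily than the hindered ring A phenol, so the quinone should return without ring A being touched.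

**Compound list**

1 | 4-(benzyloxy)-3,5-dimethoxybenzaldehyde | O=Cc1cc(OC)c(OCc2ccccc2)c(OC)c1 | starting material
2 | 4-(benzyloxy)-2-bromo-3,5-dimethoxybenzaldehyde | O=Cc1cc(OC)c(OCc2ccccc2)c(OC)c1Br | intermediate
3 | dimethyl succinate | COC(=O)CCC(=O)OC | starting material
4 | (E)-4-[4-(benzyloxy)-2-bromo-3,5-dimethoxyphenyl]-3-(methoxycarbonyl)but-3-enoic acid | COC(=O)/C(CC(=O)O)=C/c1cc(OC)c(OCc2ccccc2)c(OC)c1Br | intermediate
5 | (3S)-4-[4-(benzyloxy)-2-bromo-3,5-dimethoxyphenyl]-3-(methoxycarbonyl)butanoic acid | OC(=O)C[C@H](Cc1cc(OC)c(OCc2ccccc2)c(OC)c1Br)C(=O)OC | intermediate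
6 | (3S)-4-[4-(benzyloxy)-2-bromo-3,5-dimethoxyphenyl]-3-(hydroxymethyl)butanoic acid | OC(=O)C[C@H](Cc1cc(OC)c(OCc2ccccc2)c(OC)c1Br)CO | intermediate (not isolated)
7 | (4S)-4-{[4-(benzyloxy)-2-bromo-3,5-dimethoxyphenyl]methyl}oxolan-2-one | O=C1C[C@H](Cc2cc(OC)c(OCc3ccccc3)c(OC)c2Br)CO1 | intermediate
8 | (3S)-4-[4-(benzyloxy)-2-bromo-3,5-dimethoxyphenyl]-3-(hydroxymethyl)-N-methoxy-N-methylbutanamide | CON(C)C(=O)C[C@H](Cc1cc(OC)c(OCc2ccccc2)c(OC)c1Br)CO | intermediate
9 | 2-[(3S)-7-(benzyloxy)-6,8-dimethoxy-3,4-dihydro-2H-chromen-3-yl]-N-methoxy-N-methylacetamide | CON(C)C(=O)C[C@H]1COc2c(OC)c(OCc3ccccc3)c(OC)cc2C1 | intermediate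
10 | methyl methoxyacetate | COCC(=O)OC | starting material
11 | methyl 4-[(3S)-7-(benzyloxy)-6,8-dimethoxy-3,4-dihydro-2H-chromen-3-yl]-2-methoxy-3-oxobutanoate (C2 epimers) | COC(=O)C(OC)C(=O)C[C@H]1COc2c(OC)c(OCc3ccccc3)c(OC)cc2C1 | intermediate
12 | (3S)-7-(benzyloxy)-3-[(1Z)-3,4-dimethoxy-2,4-bis(trimethylsilyloxy)buta-1,3-dien-1-yl]-6,8-dimethoxy-3,4-dihydro-2H-chromene | COC(O[Si](C)(C)C)=C(OC)/C(O[Si](C)(C)C)=C/[C@H]1COc2c(OC)c(OCc3ccccc3)c(OC)cc2C1 | intermediate
13 | but-3-yn-2-one | CC(=O)C#C | starting material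
14 | 1-{3-[(3S)-7-(benzyloxy)-6,8-dimethoxy-3,4-dihydro-2H-chromen-3-yl]-5,6-dimethoxy-4,6-bis(trimethylsilyloxy)cyclohexa-1,4-dien-1-yl}ethan-1-one (diastereomer mixture at the two ring sp3 carbons) | CC(=O)C1=CC([C@H]2COc3c(OC)c(OCc4ccccc4)c(OC)cc3C2)C(O[Si](C)(C)C)=C(OC)C1(OC)O[Si](C)(C)C | intermediate (not isolated)
15 | 1-{5-[(3S)-7-(benzyloxy)-6,8-dimethoxy-3,4-dihydro-2H-chromen-3-yl]-2,4-dihydroxy-3-methoxyphenyl}ethan-1-one | CC(=O)c1cc([C@H]2COc3c(OC)c(OCc4ccccc4)c(OC)cc3C2)c(O)c(OC)c1O | intermediate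
16 | 1-{5-[(3S)-7-(benzyloxy)-6,8-dimethoxy-3,4-dihydro-2H-chromen-3-yl]-2,3,4-trimethoxyphenyl}ethan-1-one | CC(=O)c1cc([C@H]2COc3c(OC)c(OCc4ccccc4)c(OC)cc3C2)c(OC)c(OC)c1OC | intermediate
17 | 5-[(3S)-7-(benzyloxy)-6,8-dimethoxy-3,4-dihydro-2H-chromen-3-yl]-2,3,4-trimethoxyphenyl acetate | CC(=O)Oc1cc([C@H]2COc3c(OC)c(OCc4ccccc4)c(OC)cc3C2)c(OC)c(OC)c1OC | intermediate (not isolated)
18 | 5-[(3S)-7-(benzyloxy)-6,8-dimethoxy-3,4-dihydro-2H-chromen-3-yl]-2,3,4-trimethoxyphenol | Oc1cc([C@H]2COc3c(OC)c(OCc4ccccc4)c(OC)cc3C2)c(OC)c(OC)c1OC | intermediate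
19 | 5-[(3S)-7-(benzyloxy)-6,8-dimethoxy-3,4-dihydro-2H-chromen-3-yl]-2,3-dimethoxycyclohexa-2,5-diene-1,4-dione | COC1=C(OC)C(=O)C([C@H]2COc3c(OC)c(OCc4ccccc4)c(OC)cc3C2)=CC1=O | intermediate
20 | 5-[(3S)-7-hydroxy-6,8-dimethoxy-3,4-dihydro-2H-chromen-3-yl]-2,3-dimethoxybenzene-1,4-diol | COc1c(OC)c(O)c([C@H]2COc3c(OC)c(O)c(OC)cc3C2)cc1O | intermediate (not isolated)
21 | 5-[(3S)-7-hydroxy-6,8-dimethoxy-3,4-dihydro-2H-chromen-3-yl]-2,3-dimethoxycyclohexa-2,5-diene-1,4-dione | COC1=C(OC)C(=O)C([C@H]2COc3c(cc(OC)c(O)c3OC)C2)=CC1=O | target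

**Count and risks**

Total step count: 13. Longest linear sequence: 13 steps (1 to 21).

Steps most likely to fail:

1. Step 9 (together with the diene from step 8). The cycloaddition at the hindered, chroman-bearing diene terminus may be slow, so that hydrolysis or silyl migration of the diene, or open-chain conjugate addition without ring closure, takes over. The fallback replaces the cycloaddition by a Moore ring expansion of a squarate adduct; it sets out from 9 and comes back at 19. Amide 9 is reduced with i-Bu2AlH (THF, −78 °C) to 2-[(3S)-7-(benzyloxy)-6,8-dimethoxy-3,4-dihydro-2H-chromen-3-yl]acetaldehyde F1. Nonafluorobutanesulfonyl fluoride and a phosphazene base (DMF, 0 °C to rt) should convert it, through the enol sulfonate 2-[(3S)-7-(benzyloxy)-6,8-dimethoxy-3,4-dihydro-2H-chromen-3-yl]ethenyl nonafluorobutane-1-sulfonate F2, into (3S)-7-(benzyloxy)-3-ethynyl-6,8-dimethoxy-3,4-dihydro-2H-chromene F3. Its lithium acetylide (n-BuLi, THF, −78 °C) adds to dimethyl squarate to give 4-{[(3S)-7-(benzyloxy)-6,8-dimethoxy-3,4-dihydro-2H-chromen-3-yl]ethynyl}-4-hydroxy-2,3-dimethoxycyclobut-2-en-1-one F4. Heating F4 in p-xylene (about 140 °C) should open the four-membered ring to the alkynyl ketene and close it to quinone 19, after which step 13 follows.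

2. Step 6. The γ-hydroxy amide may return to lactone 7 under base and heat, or the palladium alkoxide may undergo β-hydride elimination with loss of bromine, faster than C–O reductive elimination. The fallback alkylates a phenol in place of arylating an alcohol; it sets out from 7 and comes back at 9. Hydroxylation of the aryl bromide (Pd2(dba)3, t-BuXPhos, KOH, dioxane/H2O, 100 °C; then HCl to re-close the lactone) gives (4S)-4-{[4-(benzyloxy)-2-hydroxy-3,5-dimethoxyphenyl]methyl}oxolan-2-one F5. Aminolysis as in step 5 gives (3S)-4-[4-(benzyloxy)-2-hydroxy-3,5-dimethoxyphenyl]-3-(hydroxymethyl)-N-methoxy-N-methylbutanamide F6. Mitsunobu cyclization (PPh3, DIAD, THF, 0 °C to rt) then closes ring C at room temperature to give 9.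

3. Step 11. Peracid oxidation of the two electron-rich rings may compete with the slow acyl-to-oxygen migration. The fallback is a Dakin route that leaves out steps 10 to 12; it sets out from 15 and comes back at 19. H2O2/NaOH (THF/H2O, 0 °C) should convert the ortho,para-dihydroxyaryl ketone 15 into 5-[(3S)-7-(benzyloxy)-6,8-dimethoxy-3,4-dihydro-2H-chromen-3-yl]-3-methoxybenzene-1,2,4-triol F7. Air oxidizes this to 5-[(3S)-7-(benzyloxy)-6,8-dimethoxy-3,4-dihydro-2H-chromen-3-yl]-2-hydroxy-3-methoxycyclohexa-2,5-diene-1,4-dione F8. O-Methylation of this vinylogous acid with Me3SiCHN2 (MeOH/toluene, rt) gives 19.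

Further compounds
F1 | step 9 | 2-[(3S)-7-(benzyloxy)-6,8-dimethoxy-3,4-dihydro-2H-chromen-3-yl]acetaldehyde | O=CC[C@H]1COc2c(OC)c(OCc3ccccc3)c(OC)cc2C1
F2 | step 9 | 2-[(3S)-7-(benzyloxy)-6,8-dimethoxy-3,4-dihydro-2H-chromen-3-yl]ethenyl nonafluorobutane-1-sulfonate | FC(F)(F)C(F)(F)C(F)(F)C(F)(F)S(=O)(=O)OC=C[C@H]1COc2c(OC)c(OCc3ccccc3)c(OC)cc2C1
F3 | step 9 | (3S)-7-(benzyloxy)-3-ethynyl-6,8-dimethoxy-3,4-dihydro-2H-chromene | C#C[C@H]1COc2c(OC)c(OCc3ccccc3)c(OC)cc2C1
F4 | step 9 | 4-{[(3S)-7-(benzyloxy)-6,8-dimethoxy-3,4-dihydro-2H-chromen-3-yl]ethynyl}-4-hydroxy-2,3-dimethoxycyclobut-2-en-1-one | COC1=C(OC)C(O)(C#C[C@H]2COc3c(OC)c(OCc4ccccc4)c(OC)cc3C2)C1=O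
F5 | step 6 | (4S)-4-{[4-(benzyloxy)-2-hydroxy-3,5-dimethoxyphenyl]methyl}oxolan-2-one | O=C1C[C@H](Cc2cc(OC)c(OCc3ccccc3)c(OC)c2O)CO1
F6 | step 6 | (3S)-4-[4-(benzyloxy)-2-hydroxy-3,5-dimethoxyphenyl]-3-(hydroxymethyl)-N-methoxy-N-methylbutanamide | CON(C)C(=O)C[C@H](Cc1cc(OC)c(OCc2ccccc2)c(OC)c1O)CO
F7 | step 11 | 5-[(3S)-7-(benzyloxy)-6,8-dimethoxy-3,4-dihydro-2H-chromen-3-yl]-3-methoxybenzene-1,2,4-triol | COc1c(O)c(O)cc([C@H]2COc3c(OC)c(OCc4ccccc4)c(OC)cc3C2)c1O
F8 | step 11 | 5-[(3S)-7-(benzyloxy)-6,8-dimethoxy-3,4-dihydro-2H-chromen-3-yl]-2-hydroxy-3-methoxycyclohexa-2,5-diene-1,4-dione | COC1=C(O)C(=O)C=C([C@H]2COc3c(OC)c(OCc4ccccc4)c(OC)cc3C2)C1=O
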